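(The runs are calculated on assumed constants.)

70.1 % of the charged reagent stands as target in the late readings of the south-west run, which is this same flask followed so far. I carry that figure as the reagent's share, the target formed per reagent charged. The readings from 60.0 min on average 42.0 % of the starting material, and at one reagent per target the charge allows 60.0 %.

- south-west: starting material 0.010 M; second substrate 10 mM; reagent 6 mM; free catalyst 100 µM; the very flask that is asked about, followed so far
- flask: starting material 0.010 M; second substrate 10.0 mM; reagent 6.00 mM; free catalyst 100 µM; time 2.5 h

south-west run (percent of the starting material charged): time / min: target / % = 10.0: 32.2; 30.0: 40.9; 60.0: 41.1; 80.0: 42.3; 120: 42.7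

(scatter of a reading: 0.5 percentage points)

- zeta: change nothing and wait 5.0 h more
- epsilon: at 2.5 h take out 90 % of the target then present, then wait 5.0 h
- eta: at 2.5 h add free catalyst, 100 % of the amount charged, then wait 5.0 h
- gamma: at 2.5 h add reagent, 100 % of the amount charged, then wait 5.0 h

- removed target is counted in
- additions bring no volume worth counting

1. target, in percent of the starting material first charged, at 2.5 h
2. the remedy with the largest gain of target, or "none" below 2 percentage points (zeta / epsilon / eta / gamma / none)
3. target present, with what was taken out counted in, in percent of the starting material first charged, after zeta
4. target present, with what was taken out counted in, in percent of the starting material first charged, after epsilon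

I climb the ladder in powers of ten. On the lowest rung, the first reading leaves 23.4 % of that level still to come, so, read as a single exponential, the burst closes at 0.145 min⁻¹, a half-time of 4.77 min. The asked time lies 1.50 powers of ten above that half-time, and the end of the wait lies 1.97 above it. Between the first reading and the last stretch, the rate of rise falls by 2.08 powers of ten. That last stretch rises 1.6 percentage points against a scatter of 0.5 points per reading, so I read a level, with a doubtful creep.

On the top rung I ask what stopped it. The 29.9 % of the reagent not found as target can have gone to the second substrate, charged level with the starting material. So I take reagent as the limiting reagent of this flask, its end marked by the level. My reckoning is then 42.0 % at 2.5 h, and the same after zeta and epsilon. On that view added catalyst brings no new reagent, so gamma is my choice: at the same share it offers 42 points more if the catalyst still works, which these readings do not show.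

The forecast differs, with 43.3 %, 49 % after zeta, 49 % after epsilon and eta as best, since “Fresh catalyst should repeat the burst”.

The flask gives 41.9 % at 2.5 h, 41.9 % after zeta, 41.9 % after epsilon, and gamma as best, gaining 7 points against 0.0093 points for eta.

    second substrate + free catalyst ⇌ catalyst intermediate B (K = 40.0 M⁻¹, k = 1200 M⁻¹ min⁻¹)
    free catalyst → spent catalyst (k = 0.0450 min⁻¹)
    starting material + free catalyst ⇌ catalyst intermediate A (K = 190 M⁻¹, k = 1600 M⁻¹ min⁻¹)
    2 starting material → self-condensation product (k = 0.0160 M⁻¹ min⁻¹)
    reagent + catalyst intermediate B → free catalyst + second product (k = 3600 M⁻¹ min⁻¹)
    reagent + catalyst intermediate A → free catalyst + target (k = 3000 M⁻¹ min⁻¹)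

Half of the turnover up to 2.5 h of reagent with catalyst intermediate A into target was done at 5.01 min, and by 75.0 min reagent stood at 0.120 % of its charge. The 29.9 % of the reagent not found as target in the readings reckons to 0.00180 M, and the flask holds 0.00181 M of second product at 150 min. Meanwhile spent catalyst grew to 94.3 % of the catalyst at 150 min. In the neighbour flask charged with 2.5 × 10⁻⁵ M of free catalyst, 18.3 % of the reagent is left at 150 min, so the share applied to the reagent used gives 34.3 % of the starting material as target, and that flask holds 34.0 %.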